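# Kazinol N by gold-catalysed furan–yne benzannulation: synthesis design

## The problem

Kazinol N (24) is a 1,3-diarylpropane. A 2-methoxy-4-hydroxyphenyl ring A is tied by an unfunctionalised three-carbon chain to ring B, a pentasubstituted benzene fused to a 2,2-dimethyl-2H-pyran. In chromene numbering, C8a carries the pyran oxygen O1, C8 a free hydroxyl, C7 the only ring hydrogen, C6 the arylpropyl chain, C5 a prenyl group and C4a the C3=C4 alkene. The target has no stereocentre, so the difficulty is purely regiochemical: five contiguous substituents on one benzene ring, and two neighbouring oxygens that must end up differently (one a tertiary alkyl ether, one free). The C5 prenyl group is meta to both oxygens and so out of reach of Claisen or ortho-directed chemistry. The fragile elements are the prenyl alkene, the chromene double bond, the electron-rich ring B and the two phenols, which argues against strongly acidic or oxidising late steps. The enabling feature is the triad O1 on C8a, free OH on C8 and H on C7. This is what a furan leaves behind when it is tethered through C2 to an alkynyl ether and cycloisomerised: the alkyne carbons become C8a and C8, the furan oxygen moves to C8, and furan C3, C4 and C5 become C5, C6 and C7 with prenyl, chain and hydrogen already in place.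

## Retrosynthesis

**24 back to 22.** No skeletal bond is cut. The ring A phenol is traced to its triisopropylsilyl ether 23, and the C3=C4 alkene of 23 to a C4 methoxy group in chroman 22. The alkene cannot be carried through the ring-forming step, because the tether would then be an allylic alkynyl ether, a class that rearranges sigmatropically with great ease. A C4 oxygen arises naturally from a carbonyl addition, and a methyl ether is preferred to a silyl ether: it cannot migrate to a neighbouring carbanion or alkoxide in the steps that build the furan. The forward reaction must ionise a benzylic ether that O1 activates, without involving the prenyl group.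

**22 back to 20 (key disconnection).** The bonds C4a–C8a and C7–C8 are cut and the C8 oxygen is returned to a furan ring. The neighbouring option, removing the substituents of ring B one at a time, would require regiocontrol on an arene at every stage. This cut removes the arene altogether and replaces it by furan 20, whose substituents can be placed by directed furan chemistry. The forward reaction must close the pyran and the benzene ring in one operation and deliver the former furan oxygen to C8 only.

**20 back to 16 and 17.** The O–C(sp) bond is cut. The two alkyne carbons (future C8a and C8) come from trichloroethylene 17 through dichlorovinyl ether 18. A tertiary alkynyl ether can lose ketene on warming, so it is unveiled last and used at once. The forward reactions must add a hindered tertiary alkoxide to dichloroacetylene and then eliminate and exchange with butyllithium without touching the furan.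

**16 back to 13 and 14.** The furan C3–prenyl bond is cut, giving bromofuran 13 and prenyl bromide 14. The bromine has a second role: earlier it directs lithiation to the adjacent C2. The forward step is a bromine–lithium exchange in the presence of an alkoxide, followed by linear prenylation.

**13 back to 8 and 9.** The bond from furan C2 to the side chain is cut; ether 12 and alcohol 11 lead back to bromofuran 8 and 3-methylbut-2-enal 9. Addition of the 2-lithiofuran to 9 brings in all five side-chain carbons and the C4 oxygen at once. The tertiary oxygen then follows by Markovnikov hydration, done before the prenyl group exists so that only one alkene is present. The alternative, formylation, aldol addition of acetone and Grignard addition, is one step longer and passes through a β-alkoxy ketone prone to elimination.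

**8 back to 5 and 6.** The furan C4–CH2 bond is cut. Hydroboration of allylarene 5 gives alkylborane 7, which is coupled once with symmetrical 3,4-dibromofuran 6. This installs the oxygen-free chain and breaks the symmetry of 6 in the same step. The forward reaction must stop after one coupling.

**5 back to 1 and 3.** The aryl–allyl bond is cut. Aryl bromide 2, the silyl ether of commercial 4-bromo-3-methoxyphenol 1, already has the ring A pattern, with bromine where the chain starts. Lithiation and allylation with allyl bromide 3 complete the fragment.

## Roads not taken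

**Alternative 1: Baeyer–Villiger ring expansion of an indanone.** The cut is the C8a–O1 bond. A peracid would insert oxygen between the carbonyl and the aryl carbon of indanone A1 to give dihydrocoumarin A2, the electron-rich aryl group migrating. Every reaction on this road is classical and no labile alkynyl ether is involved; in robustness of the individual steps it is better than the chosen plan. Its weak point is that the key step makes only one C–O bond on a benzene that must already carry four correctly placed substituents, so the regiochemical problem is only moved into the synthesis of A1. After A2, the gem-dimethyl group, the chroman closure, the prenyl group (from the bromide) and the C3=C4 alkene still have to be added. The last needs a dehydrogenation on a molecule with an electron-rich diarylpropane and benzylic positions. The chosen plan sets against this one step that fixes all six ring positions and a C3=C4 alkene that comes from a built-in leaving group, not from an oxidation.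

**Alternative 2: cleavage of a dihydronaphthalene and double Wittig olefination.** The cuts are the two trisubstituted C=C bonds. Oxidative cleavage of the isolated alkene in dihydronaphthalene A3 would give dialdehyde A4, and two equivalents of the isopropylidene phosphorus ylide would give the 2,3-diprenyl arene A5. Both side arms arise from one symmetrical operation, and the linear-versus-branched question of organometallic prenylation does not arise; in this respect it is cleaner than step 7 of the chosen route. Its weak points are several. A4 is a double arylacetaldehyde that enolises and condenses easily under the basic ylide. The cleavage must spare two electron-rich arenes. The key step closes no ring, so the pyran would still need acetal removal and an oxidative cyclisation of one prenyl group in the presence of the other. A3 itself already requires the full oxygen and chain pattern on ring B. The chosen plan is shorter and closes both rings when it forms the arene.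

**Alternative 3: late ortho-oxygenation and quinone methide electrocyclisation.** The cuts are the C8–O and O1–C2 bonds. IBX would oxidise 2,3-diprenylphenol A6 at its free ortho position to the ortho-quinone. Base would tautomerise this to a vinyl ortho-quinone methide, which closes by oxa-6π electrocyclisation to chromene A7 (identical with 23). This endgame is shorter than the chosen one, needs no protecting group on ring B and no leaving group at C4; in step economy after the arene is in hand it is better. Its weak points lie before and during the key step. A6, with two adjacent prenyl groups next to the chain, is no easier to assemble regioselectively than furan 20. The ortho-quinone is an electron-poor diene beside electron-rich alkenes and can dimerise. Tautomerisation can also start from the C5 prenyl group and give a para-quinone methide. The chosen plan sets against it a non-oxidative construction in which the oxygen pattern and all substituent positions are fixed by connectivity.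

Key step: step 10

Assumption: the C4 stereocentre carried by 11 to 22 is destroyed in step 11, so these compounds are made and used as racemates (21 as a mixture of diastereomers) and no stereocontrol is attempted.

## Route

Ar denotes 2-methoxy-4-(triisopropylsilyloxy)phenyl throughout; positions in 21 to 24 use chromene numbering.

Step 1
Reactants: 1 4-bromo-3-methoxyphenol
Product: 2 (4-bromo-3-methoxyphenoxy)triisopropylsilane
Conditions: TIPSCl, imidazole, DMF, rt
Reagents that add atoms: chlorotriisopropylsilane, CC(C)[Si](Cl)(C(C)C)C(C)C
Why: Silylation of a phenol with a silyl chloride and imidazole; the triisopropylsilyl ether should survive the organolithium, hydride and aqueous-base steps ahead and is removed last with fluoride.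

Step 2
Reactants: 2 (4-bromo-3-methoxyphenoxy)triisopropylsilane; 3 allyl bromide
Product: 5 1-allyl-2-methoxy-4-(triisopropylsilyloxy)benzene, via aryllithium 4 (not isolated)
Conditions: n-BuLi, THF, −78 °C; CuBr·SMe2 (10 mol%); 3, −78 °C → rt
Reagents that add atoms: none
Why: Bromine–lithium exchange is fast at −78 °C and the lithium sits para to the silyloxy group, so no silyl migration is possible; copper-catalysed substitution of allyl bromide by the aryllithium gives the allylarene.

Step 3
Reactants: 5 1-allyl-2-methoxy-4-(triisopropylsilyloxy)benzene; 6 3,4-dibromofuran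
Product: 8 3-bromo-4-(3-Ar-propyl)furan, via alkylborane 7 (not isolated)
Conditions: 9-BBN, THF, 0 °C → rt; then 6 (3 equiv), Pd(OAc)2 (3 mol%), SPhos, aq K3PO4, THF, 50 °C
Reagents that add atoms: none
Why: 9-BBN hydroborates the terminal alkene at the terminal carbon and the B-alkyl Suzuki–Miyaura coupling joins the primary alkylborane to one C–Br bond of the symmetrical dibromide; the excess of 6 and the lower reactivity of the more electron-rich, more hindered monocoupled bromide should hold the reaction at the mono stage, and unreacted 6 can be recovered.

Step 4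
Reactants: 8 3-bromo-4-(3-Ar-propyl)furan; 9 3-methylbut-2-enal
Product: 11 racemic 1-[3-bromo-4-(3-Ar-propyl)furan-2-yl]-3-methylbut-2-en-1-ol, via 2-lithiofuran 10 (not isolated)
Conditions: LDA, THF, −78 °C; then 9, −78 °C; aq NH4Cl
Reagents that add atoms: none
Why: LDA removes the α-proton next to bromine (C2), the more acidic of the two α-positions as is known for 3-bromofurans, and the 2-furyllithium adds 1,2 to the enal; the carbinol centre forms as a racemate and is destroyed in step 11.

Step 5
Reactants: 11 racemic 1-[3-bromo-4-(3-Ar-propyl)furan-2-yl]-3-methylbut-2-en-1-ol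
Product: 12 racemic 3-bromo-2-(1-methoxy-3-methylbut-2-en-1-yl)-4-(3-Ar-propyl)furan
Conditions: NaH, MeI, THF, 0 °C → rt
Reagents that add atoms: iodomethane, CI
Why: Williamson ether synthesis on the secondary alkoxide; the methyl ether cannot migrate to the lithiated carbon of step 7 or the tertiary alkoxide of step 8, and it leaves as methanol in step 11.

Step 6
Reactants: 12 racemic 3-bromo-2-(1-methoxy-3-methylbut-2-en-1-yl)-4-(3-Ar-propyl)furan
Product: 13 racemic 4-[3-bromo-4-(3-Ar-propyl)furan-2-yl]-4-methoxy-2-methylbutan-2-ol
Conditions: Co(acac)2 (20 mol%), PhSiH3, O2 (1 atm), THF, rt; then aq Na2S2O3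
Reagents that add atoms: dioxygen, O=O
Why: Mukaiyama hydration (hydrogen-atom transfer from a cobalt hydride to the alkene, trapping of the tertiary radical by O2) should give the Markovnikov tertiary alcohol under neutral conditions that spare the furan and the furylic ether; it is placed here because the prenyl alkene, which would react in the same way, is not yet present.

Step 7
Reactants: 13 racemic 4-[3-bromo-4-(3-Ar-propyl)furan-2-yl]-4-methoxy-2-methylbutan-2-ol; 14 prenyl bromide (1-bromo-3-methylbut-2-ene)
Product: 16 racemic 4-methoxy-2-methyl-4-[3-(3-methylbut-2-en-1-yl)-4-(3-Ar-propyl)furan-2-yl]butan-2-ol, via dilithio species 15 (not isolated)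
Conditions: n-BuLi (2.2 equiv), THF, −78 °C; CuBr·SMe2 (20 mol%); 14, −78 → −20 °C; aq NH4Cl
Reagents that add atoms: none
Why: The first equivalent of n-BuLi forms the lithium alkoxide and the second exchanges bromine for lithium at −78 °C, where a 3-furyllithium holds its position; copper-catalysed substitution at the primary carbon of prenyl bromide should give the linear prenyl group, and the hindered tertiary lithium alkoxide is not alkylated at this temperature.

Step 8
Reactants: 16 racemic 4-methoxy-2-methyl-4-[3-(3-methylbut-2-en-1-yl)-4-(3-Ar-propyl)furan-2-yl]butan-2-ol; 17 trichloroethylene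
Product: 18 racemic 2-{3-[(E)-1,2-dichlorovinyloxy]-1-methoxy-3-methylbutyl}-3-(3-methylbut-2-en-1-yl)-4-(3-Ar-propyl)furan
Conditions: KH (2.2 equiv), THF, 0 °C → rt; 17, −40 °C → rt; MeOH quench
Reagents that add atoms: none
Why: The potassium alkoxide takes HCl from trichloroethylene to give dichloroacetylene and adds to it anti, the established route to (E)-1,2-dichlorovinyl ethers, which tertiary alkoxides also follow; the methyl ether, the aryl silyl ether and both alkenes are inert to KH.

Step 9
Reactants: 18 racemic 2-{3-[(E)-1,2-dichlorovinyloxy]-1-methoxy-3-methylbutyl}-3-(3-methylbut-2-en-1-yl)-4-(3-Ar-propyl)furan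
Product: 20 racemic 2-[3-(ethynyloxy)-1-methoxy-3-methylbutyl]-3-(3-methylbut-2-en-1-yl)-4-(3-Ar-propyl)furan, via lithium acetylide 19 (not isolated)
Conditions: n-BuLi (2.4 equiv), Et2O, −78 → −40 °C; MeOH, −78 °C; cold work-up, used at once
Reagents that add atoms: none
Why: n-BuLi eliminates HCl from the dichlorovinyl ether and exchanges the remaining chlorine for lithium, and cold protonation of the acetylide gives the terminal alkynyl ether; a tertiary alkynyl ether can lose ketene by a retro-ene reaction on warming, so it is kept cold and carried straight into step 10.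

Step 10
Reactants: 20 racemic 2-[3-(ethynyloxy)-1-methoxy-3-methylbutyl]-3-(3-methylbut-2-en-1-yl)-4-(3-Ar-propyl)furan
Product: 22 racemic 4-methoxy-2,2-dimethyl-5-(3-methylbut-2-en-1-yl)-6-(3-Ar-propyl)chroman-8-ol, via arene oxide 21 (not isolated)
Conditions: (Ph3P)AuNTf2 (3 mol%), CH2Cl2, 0 °C → rt
Reagents that add atoms: none
Why: The cationic monovalent gold complex binds the polarised alkynyl ether, and the furan attacks the oxygen-bearing alkyne carbon through its C2=C3 bond (ipso carbon C2) to give a spiro-fused cyclopropyl gold carbenoid; cleavage of the furan C2–O bond opens this to a (Z)-dienal carrying a vinyl gold carbenoid. The aldehyde oxygen adds to the carbene carbon to give an oxepine, which is in equilibrium with arene oxide 21 and opens to the phenol with release of the catalyst. The closest known reaction type is the gold-catalysed furan–yne phenol synthesis, which with 3-(furan-2-yl)propyl alkynyl ethers is known to give chroman-8-ols. The pyran closes by 6-exo-dig attack (bond C4a–C8a); the benzene ring closes when the oxepine undergoes 6π-electrocyclisation to the arene oxide (bond C7–C8). No stereocentre is created in the product and the C4 centre is a spectator. Two selectivities are needed: the furan must react faster than the prenyl alkene and faster than loss of the tertiary alkyl group, which the six-membered transition state, the nucleophilic trialkylfuran and the low temperature should secure; and the arene oxide must open at C7–O, which it should because the resulting cation is delocalised onto C8a and stabilised there by O1, leaving the former furan oxygen on C8.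

Step 11
Reactants: 22 racemic 4-methoxy-2,2-dimethyl-5-(3-methylbut-2-en-1-yl)-6-(3-Ar-propyl)chroman-8-ol
Product: 23 2,2-dimethyl-5-(3-methylbut-2-en-1-yl)-6-(3-Ar-propyl)-2H-chromen-8-ol
Conditions: pTsOH·H2O (5 mol%), toluene, 60 °C
Reagents that add atoms: none
Why: Acid-catalysed E1 elimination of methanol from a 4-alkoxychroman: the C4 cation is stabilised through C4a=C8a by O1 and loses a C3 proton to give the conjugated 2H-chromene, as in the classical dehydration of 2,2-dimethylchroman-4-ols; catalytic acid, moderate temperature and a short reaction time are chosen to spare the prenyl group.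

Step 12
Reactants: 23 2,2-dimethyl-5-(3-methylbut-2-en-1-yl)-6-(3-Ar-propyl)-2H-chromen-8-ol
Product: 24 Kazinol N
Conditions: TBAF, AcOH, THF, 0 °C → rt
Reagents that add atoms: none
Why: Fluoride cleaves the aryl oxygen–silicon bond; acetic acid buffers the phenoxides of the air-sensitive product, and neither alkene is affected.

## Compound list

1 | 4-bromo-3-methoxyphenol | COc1cc(O)ccc1Br | starting material
2 | (4-bromo-3-methoxyphenoxy)triisopropylsilane | COc1cc(O[Si](C(C)C)(C(C)C)C(C)C)ccc1Br | intermediate
3 | allyl bromide | C=CCBr | starting material
4 | [2-methoxy-4-(triisopropylsilyloxy)phenyl]lithium | COc1cc(O[Si](C(C)C)(C(C)C)C(C)C)ccc1[Li] | intermediate (not isolated)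
5 | 1-allyl-2-methoxy-4-(triisopropylsilyloxy)benzene | COc1cc(O[Si](C(C)C)(C(C)C)C(C)C)ccc1CC=C | intermediate
6 | 3,4-dibromofuran | Brc1cocc1Br | starting material
7 | B-(3-Ar-propyl)-9-borabicyclo[3.3.1]nonane | COc1cc(O[Si](C(C)C)(C(C)C)C(C)C)ccc1CCCB1C2CCCC1CCC2 | intermediate (not isolated)
8 | 3-bromo-4-(3-Ar-propyl)furan | COc1cc(O[Si](C(C)C)(C(C)C)C(C)C)ccc1CCCc1cocc1Br | intermediate
9 | 3-methylbut-2-enal | CC(C)=CC=O | starting material
10 | 3-bromo-2-lithio-4-(3-Ar-propyl)furan | COc1cc(O[Si](C(C)C)(C(C)C)C(C)C)ccc1CCCc1coc([Li])c1Br | intermediate (not isolated)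
11 | racemic 1-[3-bromo-4-(3-Ar-propyl)furan-2-yl]-3-methylbut-2-en-1-ol | COc1cc(O[Si](C(C)C)(C(C)C)C(C)C)ccc1CCCc1coc(C(O)C=C(C)C)c1Br | intermediate
12 | racemic 3-bromo-2-(1-methoxy-3-methylbut-2-en-1-yl)-4-(3-Ar-propyl)furan | COc1cc(O[Si](C(C)C)(C(C)C)C(C)C)ccc1CCCc1coc(C(OC)C=C(C)C)c1Br | intermediate
13 | racemic 4-[3-bromo-4-(3-Ar-propyl)furan-2-yl]-4-methoxy-2-methylbutan-2-ol | COc1cc(O[Si](C(C)C)(C(C)C)C(C)C)ccc1CCCc1coc(C(OC)CC(C)(C)O)c1Br | intermediate
14 | prenyl bromide (1-bromo-3-methylbut-2-ene) | CC(C)=CCBr | starting material
15 | lithium alkoxide of 13 with lithium in place of bromine at furan C3 (racemic) | COc1cc(O[Si](C(C)C)(C(C)C)C(C)C)ccc1CCCc1coc(C(OC)CC(C)(C)O[Li])c1[Li] | intermediate (not isolated)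
16 | racemic 4-methoxy-2-methyl-4-[3-(3-methylbut-2-en-1-yl)-4-(3-Ar-propyl)furan-2-yl]butan-2-ol | COc1cc(O[Si](C(C)C)(C(C)C)C(C)C)ccc1CCCc1coc(C(OC)CC(C)(C)O)c1CC=C(C)C | intermediate
17 | trichloroethylene | ClC=C(Cl)Cl | starting material
18 | racemic 2-{3-[(E)-1,2-dichlorovinyloxy]-1-methoxy-3-methylbutyl}-3-(3-methylbut-2-en-1-yl)-4-(3-Ar-propyl)furan | COc1cc(O[Si](C(C)C)(C(C)C)C(C)C)ccc1CCCc1coc(C(OC)CC(C)(C)O/C(Cl)=C\Cl)c1CC=C(C)C | intermediate
19 | lithium acetylide of 20 (racemic) | COc1cc(O[Si](C(C)C)(C(C)C)C(C)C)ccc1CCCc1coc(C(OC)CC(C)(C)OC#C[Li])c1CC=C(C)C | intermediate (not isolated)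
20 | racemic 2-[3-(ethynyloxy)-1-methoxy-3-methylbutyl]-3-(3-methylbut-2-en-1-yl)-4-(3-Ar-propyl)furan | COc1cc(O[Si](C(C)C)(C(C)C)C(C)C)ccc1CCCc1coc(C(OC)CC(C)(C)OC#C)c1CC=C(C)C | intermediate
21 | 7,8-epoxy-4-methoxy-2,2-dimethyl-5-(3-methylbut-2-en-1-yl)-6-(3-Ar-propyl)-3,4,7,8-tetrahydro-2H-chromene (arene oxide, racemic, mixture of diastereomers) | COC1CC(C)(C)OC2=C1C(CC=C(C)C)=C(CCCc3ccc(O[Si](C(C)C)(C(C)C)C(C)C)cc3OC)C4OC24 | intermediate (not isolated)
22 | racemic 4-methoxy-2,2-dimethyl-5-(3-methylbut-2-en-1-yl)-6-(3-Ar-propyl)chroman-8-ol | COc1cc(O[Si](C(C)C)(C(C)C)C(C)C)ccc1CCCc1cc(O)c2OC(C)(C)CC(OC)c2c1CC=C(C)C | intermediate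
23 | 2,2-dimethyl-5-(3-methylbut-2-en-1-yl)-6-(3-Ar-propyl)-2H-chromen-8-ol | COc1cc(O[Si](C(C)C)(C(C)C)C(C)C)ccc1CCCc1cc(O)c2OC(C)(C)C=Cc2c1CC=C(C)C | intermediate
24 | Kazinol N, 6-[3-(4-hydroxy-2-methoxyphenyl)propyl]-2,2-dimethyl-5-(3-methylbut-2-en-1-yl)-2H-chromen-8-ol | COc1cc(O)ccc1CCCc1cc(O)c2c(c1CC=C(C)C)C=CC(C)(C)O2 | target

## Step count and risk

Total: 12 steps. Longest linear sequence: 12 steps (1 to 24).

**Step 10 (key step).** The most likely failure is that the gold-bound tertiary alkynyl ether loses its tertiary alkyl group (ionisation, or retro-ene fragmentation to a ketene) faster than the furan attacks, because ipso attack at the fully substituted C2 beside a branched side chain and a prenyl group is crowded. Hydration of the activated alkyne by traces of water is a second drain.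

The fallback keeps the furan–alkyne benzannulation but makes it intermolecular, so that the furan attacks through its free, unhindered C5 and a robust primary alkynyl ether replaces the tertiary one. The two oxygens then exchange roles. It sets out from 16 and comes back at 24.
- 2-(Trimethylsilyl)ethanol is taken through the operations of steps 8 and 9 (KH, trichloroethylene; then n-BuLi, MeOH) via (E)-1,2-dichlorovinyl 2-(trimethylsilyl)ethyl ether F1 to [2-(ethynyloxy)ethyl]trimethylsilane F2.
- With (Ph3P)AuNTf2 in CH2Cl2, 16 and F2 should give the phenol 2-(3-hydroxy-1-methoxy-3-methylbutyl)-3-(3-methylbut-2-en-1-yl)-4-(3-Ar-propyl)-6-[2-(trimethylsilyl)ethoxy]phenol F3. The mechanism is the same carbenoid, oxepine and arene oxide sequence as in step 10. The former furan oxygen is now the free hydroxyl beside the side chain (the future O1), and the ether oxygen sits on the future C8.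
- Catalytic pTsOH in toluene should close the pyran onto the tertiary carbon and expel methanol and water, the classical closure of 2,2-dimethylchromenes, to give the chromene 8-[2-(trimethylsilyl)ethyl] ether F4.
- CsF in DMF at 80 °C should remove the 2-(trimethylsilyl)ethyl and triisopropylsilyl groups to give 24.

**Step 8.** Addition of the hindered tertiary potassium alkoxide to dichloroacetylene may be slow, leaving time for decomposition of dichloroacetylene and for silyl transfer from ring A to the alkoxide. The fallback builds the two alkyne carbons on the oxygen by olefination instead. It sets out from 16 and comes back at 20. Formic acetic anhydride and pyridine give the formate ester F5. Ramirez olefination (CBr4, PPh3, CH2Cl2) gives the 1,1-dibromovinyl ether F6. n-BuLi at −78 °C eliminates and exchanges to acetylide 19, which is protonated to 20 as in step 9.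

**Step 6.** The Mukaiyama hydration may stall, or divert to simple reduction of the alkene, or oxidise the electron-rich furan under the radical and oxygen conditions. The fallback is a carbonyl route that sets out from 8 and comes back at 13, replacing steps 4 to 6. Lithiofuran 10 is formylated with DMF to 3-bromo-4-(3-Ar-propyl)furan-2-carbaldehyde F7. The lithium enolate of acetone adds at −78 °C to give the β-hydroxy ketone F8. Me3OBF4 with 1,8-bis(dimethylamino)naphthalene gives the β-methoxy ketone F9. MeMgBr with CeCl3 at −78 °C gives 13.

**Step 3.** Over-coupling to the 3,4-dialkylfuran, or slow oxidative addition into the electron-rich 3-bromofuran with protodeboronation of 7, may erode the mono-coupling. The fallback replaces cross-coupling by polar alkylation. It sets out from 2 and comes back at 8. Aryllithium 4 opens oxetane with BF3·OEt2 at −78 °C to give 3-Ar-propan-1-ol F10. An Appel reaction (I2, PPh3, imidazole) gives 1-iodo-3-Ar-propane F11. Clean single bromine–lithium exchange of 6 (n-BuLi, Et2O, −78 °C) gives 3-bromo-4-lithiofuran F12, which is alkylated by F11 in THF/DMPU to give 8.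

**Step 7.** Migration of lithium from C3 to the free C5 of the furan before trapping, or allylic transposition giving the branched (reverse) prenyl isomer, would lower the yield of 16. The fallback replaces the organolithium by a palladium-catalysed Stille coupling of 13 with tributyl(3-methylbut-2-en-1-yl)stannane (Pd(PPh3)4, DMF, 80 °C). This tolerates the free tertiary alcohol, sets out from 13, comes back at 16 and makes no new intermediate.

## Further compounds

F1 | step 10 | (E)-1,2-dichlorovinyl 2-(trimethylsilyl)ethyl ether | C[Si](C)(C)CCO/C(Cl)=C\Cl
F2 | step 10 | [2-(ethynyloxy)ethyl]trimethylsilane | C[Si](C)(C)CCOC#C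
F3 | step 10 | racemic 2-(3-hydroxy-1-methoxy-3-methylbutyl)-3-(3-methylbut-2-en-1-yl)-4-(3-Ar-propyl)-6-[2-(trimethylsilyl)ethoxy]phenol | COc1cc(O[Si](C(C)C)(C(C)C)C(C)C)ccc1CCCc1cc(OCC[Si](C)(C)C)c(O)c(C(OC)CC(C)(C)O)c1CC=C(C)C
F4 | step 10 | 2,2-dimethyl-5-(3-methylbut-2-en-1-yl)-6-(3-Ar-propyl)-8-[2-(trimethylsilyl)ethoxy]-2H-chromene | COc1cc(O[Si](C(C)C)(C(C)C)C(C)C)ccc1CCCc1cc(OCC[Si](C)(C)C)c2OC(C)(C)C=Cc2c1CC=C(C)C
F5 | step 8 | racemic formate ester of 16 | COc1cc(O[Si](C(C)C)(C(C)C)C(C)C)ccc1CCCc1coc(C(OC)CC(C)(C)OC=O)c1CC=C(C)C
F6 | step 8 | racemic 2,2-dibromovinyl ether of 16 | COc1cc(O[Si](C(C)C)(C(C)C)C(C)C)ccc1CCCc1coc(C(OC)CC(C)(C)OC=C(Br)Br)c1CC=C(C)C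
F7 | step 6 | 3-bromo-4-(3-Ar-propyl)furan-2-carbaldehyde | COc1cc(O[Si](C(C)C)(C(C)C)C(C)C)ccc1CCCc1coc(C=O)c1Br
F8 | step 6 | racemic 4-[3-bromo-4-(3-Ar-propyl)furan-2-yl]-4-hydroxybutan-2-one | COc1cc(O[Si](C(C)C)(C(C)C)C(C)C)ccc1CCCc1coc(C(O)CC(C)=O)c1Br
F9 | step 6 | racemic 4-[3-bromo-4-(3-Ar-propyl)furan-2-yl]-4-methoxybutan-2-one | COc1cc(O[Si](C(C)C)(C(C)C)C(C)C)ccc1CCCc1coc(C(OC)CC(C)=O)c1Br
F10 | step 3 | 3-[2-methoxy-4-(triisopropylsilyloxy)phenyl]propan-1-ol | COc1cc(O[Si](C(C)C)(C(C)C)C(C)C)ccc1CCCO
F11 | step 3 | [4-(3-iodopropyl)-3-methoxyphenoxy]triisopropylsilane | COc1cc(O[Si](C(C)C)(C(C)C)C(C)C)ccc1CCCI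
F12 | step 3 | 3-bromo-4-lithiofuran | [Li]c1cocc1Br
F0 | step 7 | none | none
A1 | alternative 1 | 4-bromo-5-(3-Ar-propyl)-7-(triisopropylsilyloxy)indan-1-one | COc1cc(O[Si](C(C)C)(C(C)C)C(C)C)ccc1CCCc1cc(O[Si](C(C)C)(C(C)C)C(C)C)c2C(=O)CCc2c1Br
A2 | alternative 1 | 5-bromo-6-(3-Ar-propyl)-8-(triisopropylsilyloxy)chroman-2-one | COc1cc(O[Si](C(C)C)(C(C)C)C(C)C)ccc1CCCc1cc(O[Si](C(C)C)(C(C)C)C(C)C)c2OC(=O)CCc2c1Br
A3 | alternative 2 | 1-(methoxymethoxy)-2-(triisopropylsilyloxy)-4-(3-Ar-propyl)-5,8-dihydronaphthalene | COc1cc(O[Si](C(C)C)(C(C)C)C(C)C)ccc1CCCc1cc(O[Si](C(C)C)(C(C)C)C(C)C)c(OCOC)c2CC=CCc12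
A4 | alternative 2 | 2,2'-[3-(methoxymethoxy)-4-(triisopropylsilyloxy)-6-(3-Ar-propyl)-1,2-phenylene]diacetaldehyde | COc1cc(O[Si](C(C)C)(C(C)C)C(C)C)ccc1CCCc1cc(O[Si](C(C)C)(C(C)C)C(C)C)c(OCOC)c(CC=O)c1CC=O
A5 | alternative 2 | 3-(methoxymethoxy)-1,2-bis(3-methylbut-2-en-1-yl)-6-(3-Ar-propyl)-4-(triisopropylsilyloxy)benzene | COc1cc(O[Si](C(C)C)(C(C)C)C(C)C)ccc1CCCc1cc(O[Si](C(C)C)(C(C)C)C(C)C)c(OCOC)c(CC=C(C)C)c1CC=C(C)C
A6 | alternative 3 | 2,3-bis(3-methylbut-2-en-1-yl)-4-(3-Ar-propyl)phenol | COc1cc(O[Si](C(C)C)(C(C)C)C(C)C)ccc1CCCc1ccc(O)c(CC=C(C)C)c1CC=C(C)C
A7 | alternative 3 | 2,2-dimethyl-5-(3-methylbut-2-en-1-yl)-6-(3-Ar-propyl)-2H-chromen-8-ol (identical with 23) | COc1cc(O[Si](C(C)C)(C(C)C)C(C)C)ccc1CCCc1cc(O)c2OC(C)(C)C=Cc2c1CC=C(C)C
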